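I decided to count nucleophile rather than integrate anything, since the thing sought is an amount.

electrophile 0.20 M; protic impurity 0.0400 M; time 2.0 h

    electrophile + nucleophile → acid set free + target (k1 = 0.00308 M⁻¹ s⁻¹)
    nucleophile + acid set free ⇌ protonated nucleophile, settled at all times (K2 = 1400 M⁻¹)
    nucleophile + target → over-reaction product (k3 = 4.96 × 10⁻⁴ M⁻¹ s⁻¹)
    acid set free → by-product carried off (k4 = 2.83 × 10⁻⁴ s⁻¹)
    nucleophile + protic impurity → quenched reagent (k5 = 0.00295 M⁻¹ s⁻¹)

1. the concentration of nucleophile at which the part of the electrophile that has reacted at 2.0 h is just 50%, in M

As a first count, each electrophile that reacts takes two nucleophiles, one in the main step and one held as protonated nucleophile by the acid set free, and each protic impurity can take one more. So I folded the givens into one number, the demand: nucleophile needed per electrophile charged, the wanted part taken two times plus the ratio of impurity to electrophile, 1.20. It treats nucleophile as the limiting reagent and reads off a charge of 0.240 M.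

One number was not enough. Acid set free, while it is free, has a half-life of 0.680 h by the carrying-off step alone, shorter than the 2.0 h run, so I expected some held nucleophile to return and the true charge to lie below my figure. Over-reaction pushes the other way, but its rate constant is 0.161 of the main step's.

The forecast gave 0.216 M, counting “one consumed and one tied up by the released acid”, with slow acid loss “pulling the requirement slightly below that total”.

The simulation gives 0.210 M, which is 1.05 per electrophile charged, so the forecast stands within its tolerance. At 2.00 h, 2.59% of the charged nucleophile is still free, so 1.02 per electrophile charged is no longer free. That is less than the demand of 1.20, by 0.178, or 0.0356 M.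

The constants used here were drawn at random within sensible limits; the run is a simulation.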